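## Retrosynthetic overview

1. Target ⇒ (primary-selective isobutyrylation, Tamao–Fleming oxidation) a 2,1-benzoxasilole in which the ring carbinol C6–O is carried as C6–Si and the C1–CH2–O arm is the Si–O partner. Ring numbering of the target: C1 bears the CH2O arm, C1=C2 is the alkene, C4 bears the side chain, C6 bears OH.
2. Side chain ⇒ ring C4–C≡CH plus (R)-2-hydroxy-2-methylpent-4-enyl isobutyrate by a ruthenium-catalysed Alder-ene coupling, which makes the C(=CH2)–CH2–CH=CH unit with the (E)-alkene; the tertiary carbinol comes from (S)-2-methylglycidol.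
3. Ring ⇒ endo Diels–Alder reaction of 4-vinyl-2,2-diphenyl-2,5-dihydro-1,2-oxasilole with an (S)-4-benzyloxazolidinone acrylimide. It forms C3–C4 and C5–C6, both ring stereocentres and the C1=C2 alkene; the diene comes from propargyl alcohol and chloro(diphenyl)vinylsilane by enyne metathesis.
4. Enabling feature: the allylic 1,3-dioxygen array O–C6–C1(=C2)–CH2–O of the cyclohexene, with the C1=C2 alkene lying between the two new bonds. Tying C6 and the CH2O oxygen through silicon into a five-membered oxasilole makes the ring the retron of a 1-silyl-2-alkyl diene, which places the acyl carbon para to C1 and meta to C6, the opposite of what a 1-oxygenated diene would give.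
5. Order of ring formation: oxasilole ring (temporary, step 2), then cyclohexene ring (step 4); the oxasilole ring is opened oxidatively in step 11.

Key step: step 4

Remark on the chemistry: chloro(diphenyl)vinylsilane, (S)-4-benzyloxazolidin-2-one and (S)-2-methylglycidol are taken as commercial; the benzoxasilole intermediates are numbered Si1, O2, C3, C3a, C4–C7, C7a.

## Route

Step 1
Reactants: 1 prop-2-yn-1-ol (propargyl alcohol); 2 chloro(ethenyl)diphenylsilane
Product: 3 ethenyl(diphenyl)(prop-2-yn-1-yloxy)silane
Conditions: Et3N, DMAP (cat.), CH2Cl2, 0 °C → rt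
Reagents that add atoms: none
Why: O-silylation of the primary alcohol (nucleophilic substitution at silicon) installs the vinylsilane that later supplies the temporary ring and two of the ring carbons.

Step 2
Reactants: 3 ethenyl(diphenyl)(prop-2-yn-1-yloxy)silane
Product: 4 4-ethenyl-2,2-diphenyl-2,5-dihydro-1,2-oxasilole (ring O1–Si2–C3H=C4(vinyl)–C5H2; Si is trans to the vinyl arm across C3=C4)
Conditions: second-generation Grubbs catalyst (H2IMes)(PCy3)Cl2Ru=CHPh (5 mol%), CH2Cl2 (0.02 M), 40 °C
Reagents that add atoms: none
Why: Silicon-tethered ring-closing enyne metathesis in the exo mode: the ruthenium methylidene adds to the terminal alkyne to give a vinylcarbene at the internal carbon, which closes onto the tethered vinylsilane to the five-membered ring and leaves the 4-vinyl group, so the diene geometry is fixed by the ring and no stereocentre is formed.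

Step 3
Reactants: 5 (4S)-4-benzyl-1,3-oxazolidin-2-one; 6 prop-2-enoyl chloride (acryloyl chloride)
Product: 7 (4S)-4-benzyl-3-(prop-2-enoyl)-1,3-oxazolidin-2-one
Conditions: Et3N, LiCl, THF, −20 °C → rt
Reagents that add atoms: none
Why: N-acylation of the oxazolidinone under LiCl/amine mediation gives the chelating chiral dienophile without touching the existing stereocentre.

Step 4
Reactants: 4 4-ethenyl-2,2-diphenyl-2,5-dihydro-1,2-oxasilole; 7 (4S)-4-benzyl-3-(prop-2-enoyl)-1,3-oxazolidin-2-one
Product: 8 (4S)-4-benzyl-3-{[(6S,7aS)-1,1-diphenyl-1,3,5,6,7,7a-hexahydro-2,1-benzoxasilol-6-yl]carbonyl}-1,3-oxazolidin-2-one (cyclohexene fused to the oxasilolane, alkene C3a=C4, acyl group at C6 and Si at C7a cis)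
Conditions: Et2AlCl (1.4 equiv), CH2Cl2, −78 °C; aq. potassium sodium tartrate
Reagents that add atoms: none
Why: Diels–Alder reaction of the aluminium-chelated s-cis acrylimide with diene 4 through an asynchronous endo transition state, the closest known type being the Et2AlCl-promoted cycloaddition of N-acryloyloxazolidinones with 2-substituted dienes such as isoprene. The cyclohexene ring is closed by an intermolecular [4+2] cycloaddition that forms C6–C5 and C7–C7a of 8 (C4–C3 and C5–C6 of the target ring) and leaves the alkene at C3a=C4 (C1=C2 of the target). The stereocentre at the acyl-bearing carbon is set by the auxiliary: the benzyl group shields the re face of the α-carbon, so the diene adds to the si face and C6 should be (S). The silicon-bearing stereocentre is set relative to it by the endo rule: the five-membered ring holds silicon in the outside position of the diene terminus, so endo addition places Si and the acyl group cis and C7a should be (S). The selectivity needed is bonding of the unsubstituted dienophile carbon to the silicon-bearing diene terminus; it is secured by the para-directing 2-alkyl substituent, by β-silicon stabilisation of the positive charge that builds up on the adjacent ring carbon, and by the bulk of SiPh2, which keeps the auxiliary-bearing carbon at the free CH2 terminus.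

Step 5
Reactants: 8 (4S)-4-benzyl-3-{[(6S,7aS)-1,1-diphenyl-1,3,5,6,7,7a-hexahydro-2,1-benzoxasilol-6-yl]carbonyl}-1,3-oxazolidin-2-one
Product: 9 (6S,7aS)-N-methoxy-N-methyl-1,1-diphenyl-1,3,5,6,7,7a-hexahydro-2,1-benzoxasilole-6-carboxamide
Conditions: AlMe3, MeNH(OMe)·HCl, CH2Cl2, 0 °C → rt
Reagents that add atoms: N,O-dimethylhydroxylamine hydrochloride, CNOC.Cl
Why: Aluminium amide transamidation at the exocyclic acyl group gives the N-methoxy-N-methylamide and releases the auxiliary, without touching a stereocentre and without creating a free hydroxyl next to the siloxane.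

Step 6
Reactants: 9 (6S,7aS)-N-methoxy-N-methyl-1,1-diphenyl-1,3,5,6,7,7a-hexahydro-2,1-benzoxasilole-6-carboxamide
Product: 11 (6S,7aS)-1,1-diphenyl-1,3,5,6,7,7a-hexahydro-2,1-benzoxasilole-6-carbaldehyde, via aluminium hemiaminal 10 (not isolated)
Conditions: i-Bu2AlH, THF, −78 °C; aq. potassium sodium tartrate
Reagents that add atoms: none
Why: Partial hydride reduction of the N-methoxy-N-methylamide stops at the chelated aluminium hemiaminal 10, which releases the aldehyde only on work-up, so over-reduction and enolisation of the α-stereocentre should be avoided.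

Step 7
Reactants: 11 (6S,7aS)-1,1-diphenyl-1,3,5,6,7,7a-hexahydro-2,1-benzoxasilole-6-carbaldehyde
Product: 13 (6S,7aS)-6-ethynyl-1,1-diphenyl-1,3,5,6,7,7a-hexahydro-2,1-benzoxasilole, via diazoalkene 12 (not isolated)
Conditions: Me3SiCHN2, n-BuLi, THF, −78 °C → rt
Reagents that add atoms: (trimethylsilyl)diazomethane, C[Si](C)(C)C=[N+]=[N-]
Why: Colvin rearrangement (addition of lithiated trimethylsilyldiazomethane, Peterson-type loss of silanolate to diazoalkene 12, loss of N2 and 1,2-hydrogen shift of the alkylidene carbene) gives the terminal alkyne under aprotic low-temperature conditions that should spare the Si–O bond and the α-stereocentre.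

Step 8
Reactants: 14 [(2S)-2-methyloxiran-2-yl]methanol ((S)-2-methylglycidol)
Product: 15 (2R)-2-methylpent-4-ene-1,2-diol
Conditions: CH2=CHMgBr (3 equiv), CuI (10 mol%), THF, −30 → 0 °C; aq. NH4Cl
Reagents that add atoms: vinylmagnesium bromide, C=C[Mg]Br
Why: Copper-catalysed Grignard opening of the 2,2-disubstituted epoxide at its CH2 terminus (SN2) leaves the quaternary carbinol carbon untouched, so the descriptor changes from (S) to (R) only through the change in substituent priorities.

Step 9
Reactants: 15 (2R)-2-methylpent-4-ene-1,2-diol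
Product: 16 (2R)-2-hydroxy-2-methylpent-4-en-1-yl 2-methylpropanoate
Conditions: i-PrCOCl (1.05 equiv), 2,4,6-collidine, CH2Cl2, −40 → 0 °C
Reagents that add atoms: 2-methylpropanoyl chloride, CC(C)C(=O)Cl
Why: Chemoselective acylation of the primary hydroxyl with an acid chloride and a hindered pyridine base; the tertiary hydroxyl should not react.

Step 10
Reactants: 13 (6S,7aS)-6-ethynyl-1,1-diphenyl-1,3,5,6,7,7a-hexahydro-2,1-benzoxasilole; 16 (2R)-2-hydroxy-2-methylpent-4-en-1-yl 2-methylpropanoate
Product: 17 (2R,3E)-6-[(6S,7aS)-1,1-diphenyl-1,3,5,6,7,7a-hexahydro-2,1-benzoxasilol-6-yl]-2-hydroxy-2-methylhepta-3,6-dien-1-yl 2-methylpropanoate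
Conditions: [CpRu(NCMe)3]PF6 (10 mol%), acetone, rt
Reagents that add atoms: none
Why: Ruthenium-catalysed alkene–alkyne coupling of Alder-ene type (ruthenacyclopentene, β-hydride elimination, reductive elimination) should give the branched 1,4-diene: the C–C bond forms at the internal alkyne carbon, the alkyne terminus becomes the 1,1-disubstituted =CH2, and the alkene of 16 moves into the (E)-disubstituted position next to the carbinol, while the trisubstituted ring alkene and the stereocentres are not engaged.

Step 11
Reactants: 17 (2R,3E)-6-[(6S,7aS)-1,1-diphenyl-1,3,5,6,7,7a-hexahydro-2,1-benzoxasilol-6-yl]-2-hydroxy-2-methylhepta-3,6-dien-1-yl 2-methylpropanoate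
Product: 18 (2R,3E)-2-hydroxy-6-[(1S,3S)-3-hydroxy-4-(hydroxymethyl)cyclohex-4-en-1-yl]-2-methylhepta-3,6-dien-1-yl 2-methylpropanoate
Conditions: 30% aq. H2O2, KF, KHCO3, THF/MeOH (1:1), rt → 40 °C
Reagents that add atoms: hydrogen peroxide, OO
Why: Tamao–Fleming oxidation: the fluoride- and peroxide-activated silicon undergoes 1,2-migration of the allylic ring carbon from Si to O with retention and without allylic transposition, and hydrolysis of the Si–O bonds then unveils the (S)-carbinol cis to the side chain together with the hydroxymethyl group.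

Step 12
Reactants: 18 (2R,3E)-2-hydroxy-6-[(1S,3S)-3-hydroxy-4-(hydroxymethyl)cyclohex-4-en-1-yl]-2-methylhepta-3,6-dien-1-yl 2-methylpropanoate
Product: 19 [(4S,6S)-6-hydroxy-4-[(4E,6R)-6-hydroxy-6-methyl-7-(2-methylpropanoyloxy)hepta-1,4-dien-2-yl]cyclohex-1-en-1-yl]methyl 2-methylpropanoate (target, CNP0599657.1)
Conditions: i-PrCOCl (1.1 equiv), 2,4,6-collidine, CH2Cl2, −78 °C
Reagents that add atoms: 2-methylpropanoyl chloride, CC(C)C(=O)Cl
Why: Kinetically controlled acylation with an acid chloride and collidine at low temperature should take the primary allylic hydroxyl in preference to the neighbouring secondary allylic and the tertiary hydroxyl, which completes the target.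

## Compound list

1 | prop-2-yn-1-ol | C#CCO | starting material
2 | chloro(ethenyl)diphenylsilane | C=C[Si](Cl)(c1ccccc1)c1ccccc1 | starting material
3 | ethenyl(diphenyl)(prop-2-yn-1-yloxy)silane | C=C[Si](OCC#C)(c1ccccc1)c1ccccc1 | intermediate
4 | 4-ethenyl-2,2-diphenyl-2,5-dihydro-1,2-oxasilole | C=CC1=C[Si](c2ccccc2)(c2ccccc2)OC1 | intermediate
5 | (4S)-4-benzyl-1,3-oxazolidin-2-one | O=C1OC[C@H](Cc2ccccc2)N1 | starting material
6 | prop-2-enoyl chloride | C=CC(=O)Cl | starting material
7 | (4S)-4-benzyl-3-(prop-2-enoyl)-1,3-oxazolidin-2-one | C=CC(=O)N1[C@@H](Cc2ccccc2)COC1=O | intermediate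
8 | (4S)-4-benzyl-3-{[(6S,7aS)-1,1-diphenyl-1,3,5,6,7,7a-hexahydro-2,1-benzoxasilol-6-yl]carbonyl}-1,3-oxazolidin-2-one | O=C(N1[C@@H](Cc2ccccc2)COC1=O)[C@H]1CC=C2CO[Si](c3ccccc3)(c3ccccc3)[C@H]2C1 | intermediate
9 | (6S,7aS)-N-methoxy-N-methyl-1,1-diphenyl-1,3,5,6,7,7a-hexahydro-2,1-benzoxasilole-6-carboxamide | CON(C)C(=O)[C@H]1CC=C2CO[Si](c3ccccc3)(c3ccccc3)[C@H]2C1 | intermediate
10 | {[(6S,7aS)-1,1-diphenyl-1,3,5,6,7,7a-hexahydro-2,1-benzoxasilol-6-yl][methoxy(methyl)amino]methoxy}bis(2-methylpropyl)alumane (aluminium hemiaminal, not isolated) | CON(C)C(O[Al](CC(C)C)CC(C)C)[C@H]1CC=C2CO[Si](c3ccccc3)(c3ccccc3)[C@H]2C1 | intermediate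
11 | (6S,7aS)-1,1-diphenyl-1,3,5,6,7,7a-hexahydro-2,1-benzoxasilole-6-carbaldehyde | O=C[C@H]1CC=C2CO[Si](c3ccccc3)(c3ccccc3)[C@H]2C1 | intermediate
12 | (6S,7aS)-6-(2-diazoethenyl)-1,1-diphenyl-1,3,5,6,7,7a-hexahydro-2,1-benzoxasilole (diazoalkene, not isolated) | [N-]=[N+]=C=C[C@H]1CC=C2CO[Si](c3ccccc3)(c3ccccc3)[C@H]2C1 | intermediate
13 | (6S,7aS)-6-ethynyl-1,1-diphenyl-1,3,5,6,7,7a-hexahydro-2,1-benzoxasilole | C#C[C@H]1CC=C2CO[Si](c3ccccc3)(c3ccccc3)[C@H]2C1 | intermediate
14 | [(2S)-2-methyloxiran-2-yl]methanol | C[C@]1(CO)CO1 | starting material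
15 | (2R)-2-methylpent-4-ene-1,2-diol | C=CC[C@@](C)(O)CO | intermediate
16 | (2R)-2-hydroxy-2-methylpent-4-en-1-yl 2-methylpropanoate | C=CC[C@@](C)(O)COC(=O)C(C)C | intermediate
17 | (2R,3E)-6-[(6S,7aS)-1,1-diphenyl-1,3,5,6,7,7a-hexahydro-2,1-benzoxasilol-6-yl]-2-hydroxy-2-methylhepta-3,6-dien-1-yl 2-methylpropanoate | C=C(C/C=C/[C@@](C)(O)COC(=O)C(C)C)[C@H]1CC=C2CO[Si](c3ccccc3)(c3ccccc3)[C@H]2C1 | intermediate
18 | (2R,3E)-2-hydroxy-6-[(1S,3S)-3-hydroxy-4-(hydroxymethyl)cyclohex-4-en-1-yl]-2-methylhepta-3,6-dien-1-yl 2-methylpropanoate | C=C(C/C=C/[C@@](C)(O)COC(=O)C(C)C)[C@H]1CC=C(CO)[C@@H](O)C1 | intermediate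
19 | [(4S,6S)-6-hydroxy-4-[(4E,6R)-6-hydroxy-6-methyl-7-(2-methylpropanoyloxy)hepta-1,4-dien-2-yl]cyclohex-1-en-1-yl]methyl 2-methylpropanoate | C=C(C/C=C/[C@@](C)(O)COC(=O)C(C)C)[C@H]1CC=C(COC(=O)C(C)C)[C@@H](O)C1 | target

## Step count and risks

Total step count: 12.
Longest linear sequence: 9 steps (1, 2, 4, 5, 6, 7, 10, 11, 12).

Step 4. What may go wrong: Lewis-acid-induced ipso-protodesilylation or opening of the vinylsilane diene under Et2AlCl, or erosion of endo control. Fallback: set out from diene 4 and replace auxiliary and Lewis-acid control by iminium-ion organocatalysis. Acrolein with (5S)-5-benzyl-2,2,3-trimethylimidazolidin-4-one trifluoroacetate (20 mol%) in CH3CN containing about two equivalents of water at −20 °C should add endo to the si face of the (E)-iminium ion, whose re face the benzyl group shields. This should give aldehyde 11 directly, where the route is rejoined; steps 3, 5 and 6 then fall away. The water content is kept low to spare the Si–O bond. This fallback makes no new compound (F0).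

Step 10. What may go wrong: competing C–C bond formation at the alkyne terminus, which leads to the linear 1,4-diene, or slow turnover because the hydroxy ester binds ruthenium. Fallback: set out from alkyne 13 and build the side chain by two C–C bond formations of a different type. Markovnikov syn-allylindation of the terminal alkyne (allyl bromide, indium powder (In), THF, 70 °C; aqueous work-up) should give the skipped diene (6S,7aS)-6-(penta-1,4-dien-2-yl)-1,1-diphenyl-1,3,5,6,7,7a-hexahydro-2,1-benzoxasilole F1. In parallel, epoxide 14 is homologated with dimethylsulfonium methylide (Me3SI, n-BuLi, THF, −10 °C → rt) to (2R)-2-methylbut-3-ene-1,2-diol F2, which is acylated as in step 9 to (2R)-2-hydroxy-2-methylbut-3-en-1-yl 2-methylpropanoate F3. Cross-metathesis of F1 with F3 (second-generation Hoveyda–Grubbs catalyst (H2IMes)Cl2Ru=CH(C6H4-2-O-i-Pr), CH2Cl2, 40 °C) should join the two monosubstituted alkenes with (E) selectivity and give 17, where the route is rejoined.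

Step 2. What may go wrong: oligomerisation by intermolecular enyne metathesis, or arrest of the ruthenium carbene at the hindered vinylsilane before the five-membered ring closes. Fallback: set out from propargyl alcohol 1 and make the ring by carbometalation instead of metathesis. Hydroxyl-directed, copper-catalysed anti-carbomagnesiation (CH2=CHMgBr, CuI (10 mol%), THF) gives the chelated alkenylmagnesium alkoxide, which is quenched with I2 to (2Z)-2-(iodomethylidene)but-3-en-1-ol F4. O-Deprotonation and iodine–lithium exchange (n-BuLi, then t-BuLi, Et2O, −78 °C) followed by Ph2SiCl2 should close the Si–C and Si–O bonds to diene 4, where the route is rejoined. The syn relation of CH2O and the metal enforced by the chelate is the ring geometry of 4.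

Further compounds
F0 | step 4 | none | none
F1 | step 10 | (6S,7aS)-6-(penta-1,4-dien-2-yl)-1,1-diphenyl-1,3,5,6,7,7a-hexahydro-2,1-benzoxasilole | C=CCC(=C)[C@H]1CC=C2CO[Si](c3ccccc3)(c3ccccc3)[C@H]2C1
F2 | step 10 | (2R)-2-methylbut-3-ene-1,2-diol | C=C[C@@](C)(O)CO
F3 | step 10 | (2R)-2-hydroxy-2-methylbut-3-en-1-yl 2-methylpropanoate | C=C[C@@](C)(O)COC(=O)C(C)C
F4 | step 2 | (2Z)-2-(iodomethylidene)but-3-en-1-ol | OC/C(C=C)=C\I
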